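A direct plan would open 2,3-epoxycyclohexanone A2 with the phenoxide of 5-bromo-2-methoxyphenol A1 and dehydrate to aryloxyenone A3. It would then convert the enone ring of A3 into the tribromophenol ring of methyl ether A4 with four equivalents of Br2 in one flask, and finish by O-demethylation with BBr3. Its weakest steps would be:
- the fourfold bromination with aromatization, because vinylic bromination, α'-bromination, loss of HBr and two aromatic brominations would have to follow one another at exact stoichiometry while ring A and C5 stay untouched;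
- the demethylation, which would add a step without adding complexity;
- the epoxide opening, in which the base-sensitive epoxy ketone could self-condense before the weakly nucleophilic phenoxide attacks.

The route would rest on cutting the bond between the ether oxygen and C1 of ring A (the bromohydroxyphenoxy ring), the carbon next to C2–OH, with ring A entering as an α-oxo carbene from ortho-quinone diazide 7. Ring B is read as a 2,3,5,6-tetrabromophenoxy group in which one ortho bromine is later exchanged for OH; the two ortho bromines are equivalent, so no choice between them is needed. In the key step a rhodium carbenoid would insert into the O–H bond of 4, forming the triply ortho-substituted ether and the ring A phenol at once with all bromines in place. No bromination of the assembled ether, no aromatization of a carbocycle and no protecting group would remain.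

Key step: step 3

Remark: the target has no stereocentre. 2,3,5,6-Tetrabromophenol is assumed not to be available in quantity and is made in step 1. Quinone diazide 7 would be handled only in solution and in the dark.

Step 1
Reactants: 1 1,2,4,5-tetrabromobenzene
Product: 4 2,3,5,6-tetrabromophenol, via aryllithium 2 (not isolated), via lithium aryltriisopropoxyborate 3 (not isolated)
Conditions: B(OiPr)3 (1.5 equiv), THF, −78 °C, LiN(iPr)2 (1.1 equiv) added dropwise, 1 h; then AcOH, 30% aq H2O2, 0 → 23 °C
Reagents that add atoms: hydrogen peroxide, OO
Why: The C–H of 1 lies between two bromines and should be acidic enough for LiN(iPr)2; aryllithium 2 should be captured by the B(OiPr)3 already present before it can lose LiBr, the anionic borate 3 should resist a second deprotonation, and oxidation replaces boron by OH at the same carbon (directed lithiation with in situ quench, then boronate oxidation).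

Step 2
Reactants: 5 2-amino-4-bromophenol
Product: 7 4-bromo-6-diazocyclohexa-2,4-dien-1-one, via diazonium chloride 6 (not isolated)
Conditions: NaNO2 (1.05 equiv), 2 M aq HCl, 0 °C, 30 min; NaHCO3 to pH 7; extraction into CH2Cl2, Na2SO4, 4 Å molecular sieves; kept as a cold solution in the dark
Reagents that add atoms: sodium nitrite, [Na+].[O-]N=O
Why: Diazotization of the ortho-aminophenol should give diazonium salt 6, whose acidic phenol is deprotonated at pH 7 to the neutral, extractable ortho-quinone diazide; the solution would not be evaporated to dryness because dry quinone diazides can decompose violently.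

Step 3
Reactants: 7 4-bromo-6-diazocyclohexa-2,4-dien-1-one; 4 2,3,5,6-tetrabromophenol
Product: 9 4-bromo-2-(2,3,5,6-tetrabromophenoxy)phenol, via rhodium carbenoid 8 (not isolated)
Conditions: 4 (2.0 equiv), Rh2(OAc)4 (2 mol %), 4 Å molecular sieves, CH2Cl2, 35 °C, dark; 7 (1.0 equiv) in CH2Cl2 added over 4 h
Reagents that add atoms: none
Why: Rh2(OAc)4 should expel N2 from 7 to give the electrophilic quinoid carbenoid 8, the hydroxyl oxygen of 4 should add to its carbene carbon, and proton transfer from the oxonium ylide to the carbonyl oxygen (directly or through the 6-aryloxydienone tautomer) should aromatize ring A and release the catalyst. The closest known reaction types are the rhodium-carbenoid O–H insertion of α-diazo carbonyl compounds into phenols and the O–H insertion of ortho-quinone diazides into alcohols, which gives 2-alkoxyphenols and 1-alkoxy-2-naphthols. No ring is closed and no stereocentre is formed; the regiochemistry of ring A is fixed because the new C–O bond can only arise at the diazo carbon, next to the oxygen and meta to bromine. The step needs O–H insertion into 4 to win over Wolff ring contraction, over insertion into the O–H of product 9 and over C–H attack on an arene: metal catalysis at 35 °C in the dark disfavours the Wolff path, the excess and higher acidity of 4 together with slow addition of 7 disfavour attack on 9, and the only C–H of 4 lies between two bromines on a deactivated ring. The planar carbenoid carbon should tolerate the two ortho bromines of 4, which would slow an SNAr or Ullmann reaction at this oxygen.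

Step 4
Reactants: 9 4-bromo-2-(2,3,5,6-tetrabromophenoxy)phenol
Product: 13 3,4,6-tribromo-2-(5-bromo-2-hydroxyphenoxy)phenol, via chloromagnesium phenoxide 10 (not isolated), via aryl Grignard reagent 11 (not isolated), via dimethyl arylboronate 12 (not isolated)
Conditions: iPrMgCl·LiCl (2.1 equiv), THF, −40 °C, 1 h; B(OMe)3 (3 equiv), −40 → 0 °C; then AcOH, 30% aq H2O2, 0 → 23 °C
Reagents that add atoms: hydrogen peroxide, OO
Why: After the first equivalent has deprotonated the phenol (10), bromine–magnesium exchange should take place at one of the two equivalent ring B bromines ortho to the ether oxygen, because only there is the carbanion flanked by two σ-acceptors (O and Br) and within reach of the neighbouring magnesium phenoxide, while the ring A bromine sits para to an O–Mg group on an electron-rich ring; borate capture and boronate oxidation under acidic conditions then put OH at that carbon.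

Compound list
1 | 1,2,4,5-tetrabromobenzene | Brc1cc(Br)c(Br)cc1Br | starting material
2 | (2,3,5,6-tetrabromophenyl)lithium | [Li]c1c(Br)c(Br)cc(Br)c1Br | intermediate
3 | lithium triisopropoxy(2,3,5,6-tetrabromophenyl)borate | [Li+].CC(C)O[B-](OC(C)C)(OC(C)C)c1c(Br)c(Br)cc(Br)c1Br | intermediate
4 | 2,3,5,6-tetrabromophenol | Oc1c(Br)c(Br)cc(Br)c1Br | intermediate
5 | 2-amino-4-bromophenol | Nc1cc(Br)ccc1O | starting material
6 | 5-bromo-2-hydroxybenzenediazonium chloride | Oc1ccc(Br)cc1[N+]#N.[Cl-] | intermediate
7 | 4-bromo-6-diazocyclohexa-2,4-dien-1-one (ortho-quinone diazide) | O=C1C=CC(Br)=CC1=[N+]=[N-] | intermediate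
8 | carbenoid of Rh2(OAc)4 with 5-bromo-2-oxocyclohexa-3,5-dien-1-ylidene (one rhodium atom drawn, acetate ligands omitted) | O=C1C=CC(Br)=CC1=[Rh] | intermediate
9 | 4-bromo-2-(2,3,5,6-tetrabromophenoxy)phenol | Oc1ccc(Br)cc1Oc1c(Br)c(Br)cc(Br)c1Br | intermediate
10 | chloromagnesium 4-bromo-2-(2,3,5,6-tetrabromophenoxy)phenoxide | Cl[Mg]Oc1ccc(Br)cc1Oc1c(Br)c(Br)cc(Br)c1Br | intermediate
11 | chloromagnesium 4-bromo-2-[3,5,6-tribromo-2-(chloromagnesio)phenoxy]phenoxide | Cl[Mg]Oc1ccc(Br)cc1Oc1c([Mg]Cl)c(Br)cc(Br)c1Br | intermediate
12 | dimethyl [3,4,6-tribromo-2-(5-bromo-2-(chloromagnesiooxy)phenoxy)phenyl]boronate | Cl[Mg]Oc1ccc(Br)cc1Oc1c(B(OC)OC)c(Br)cc(Br)c1Br | intermediate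
13 | 3,4,6-tribromo-2-(5-bromo-2-hydroxyphenoxy)phenol (achiral) | Oc1ccc(Br)cc1Oc1c(O)c(Br)cc(Br)c1Br | target

Total step count: 4
Longest linear sequence: 3 steps (1 → 4 → 9 → 13, or 5 → 7 → 9 → 13)

Steps most likely to fail

Step 3. The carbenoid may be diverted by Wolff ring contraction, by insertion into the O–H of 9 to give oligomeric ethers or by traces of water, or 7 may decompose before it reaches the catalyst. The fallback sets out from 4 and comes back at 9. The potassium salt of 4 would displace fluoride from 4-bromo-2-fluoro-1-nitrobenzene F1 (K2CO3, DMSO, 100 °C; SNAr activated by the ortho nitro group) to give 4-bromo-1-nitro-2-(2,3,5,6-tetrabromophenoxy)benzene F2. Reduction with Fe and NH4Cl in aqueous EtOH would give 4-bromo-2-(2,3,5,6-tetrabromophenoxy)aniline F3. Diazotization (NaNO2, aqueous H2SO4, 0 °C) to 4-bromo-2-(2,3,5,6-tetrabromophenoxy)benzenediazonium hydrogensulfate F4 and hydroxylation with Cu2O and Cu(NO3)2 in water at 23 °C would give phenol 9.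

Step 4. Exchange may occur at a meta bromine of ring B or at the ring A bromine, the ortho-bromoaryl Grignard reagent may lose MgBrCl to an aryne, or the crowded boronate may protodeboronate during oxidation. The fallback sets out from 7 and comes back at 13, with the ring B oxygen in place before the ether is made. 2-Bromo-6-methoxyphenol F5 would be acetylated (Ac2O, pyridine) to 2-bromo-6-methoxyphenyl acetate F6. Bromination para and ortho to the methoxy group (Br2, NaOAc, AcOH, 50 °C) would give 2,3,5-tribromo-6-methoxyphenyl acetate F7, and deacetylation (K2CO3, MeOH) would give 2,3,5-tribromo-6-methoxyphenol F8. Insertion of the carbenoid from 7 into the O–H of F8 under the conditions of step 3 would give 4-bromo-2-(2,3,5-tribromo-6-methoxyphenoxy)phenol F9, and BBr3 (CH2Cl2, −78 → 0 °C) would cleave the methyl ether to 13.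

Step 1. Aryllithium 2 may lose LiBr to an aryne, bromine may migrate between rings (halogen dance), or a second metalation may occur before borate capture. The fallback sets out from 1 and comes back at 4. Nitration (fuming HNO3, H2SO4, 50 °C) would give 1,2,4,5-tetrabromo-3-nitrobenzene F10, and reduction with SnCl2 in EtOH and aqueous HCl would give 2,3,5,6-tetrabromoaniline F11. Diazotization (NaNO2, H2SO4, 0 °C) to 2,3,5,6-tetrabromobenzenediazonium hydrogensulfate F12 and hydroxylation with Cu2O and Cu(NO3)2 in water would give 4.

Further compounds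
F1 | step 3 | 4-bromo-2-fluoro-1-nitrobenzene (purchased) | O=[N+]([O-])c1ccc(Br)cc1F
F2 | step 3 | 4-bromo-1-nitro-2-(2,3,5,6-tetrabromophenoxy)benzene | O=[N+]([O-])c1ccc(Br)cc1Oc1c(Br)c(Br)cc(Br)c1Br
F3 | step 3 | 4-bromo-2-(2,3,5,6-tetrabromophenoxy)aniline | Nc1ccc(Br)cc1Oc1c(Br)c(Br)cc(Br)c1Br
F4 | step 3 | 4-bromo-2-(2,3,5,6-tetrabromophenoxy)benzenediazonium hydrogensulfate | N#[N+]c1ccc(Br)cc1Oc1c(Br)c(Br)cc(Br)c1Br.OS(=O)(=O)[O-]
F5 | step 4 | 2-bromo-6-methoxyphenol (purchased) | COc1cccc(Br)c1O
F6 | step 4 | 2-bromo-6-methoxyphenyl acetate | COc1cccc(Br)c1OC(C)=O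
F7 | step 4 | 2,3,5-tribromo-6-methoxyphenyl acetate | COc1c(Br)cc(Br)c(Br)c1OC(C)=O
F8 | step 4 | 2,3,5-tribromo-6-methoxyphenol | COc1c(Br)cc(Br)c(Br)c1O
F9 | step 4 | 4-bromo-2-(2,3,5-tribromo-6-methoxyphenoxy)phenol | COc1c(Br)cc(Br)c(Br)c1Oc1cc(Br)ccc1O
F10 | step 1 | 1,2,4,5-tetrabromo-3-nitrobenzene | O=[N+]([O-])c1c(Br)c(Br)cc(Br)c1Br
F11 | step 1 | 2,3,5,6-tetrabromoaniline | Nc1c(Br)c(Br)cc(Br)c1Br
F12 | step 1 | 2,3,5,6-tetrabromobenzenediazonium hydrogensulfate | N#[N+]c1c(Br)c(Br)cc(Br)c1Br.OS(=O)(=O)[O-]
A1 | direct plan | 5-bromo-2-methoxyphenol | COc1ccc(Br)cc1O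
A2 | direct plan | (±)-2,3-epoxycyclohexan-1-one (racemic, one enantiomer drawn) | O=C1CCC[C@@H]2O[C@H]12
A3 | direct plan | 2-(5-bromo-2-methoxyphenoxy)cyclohex-2-en-1-one | O=C1CCCC=C1Oc1cc(Br)ccc1OC
A4 | direct plan | 3,4,6-tribromo-2-(5-bromo-2-methoxyphenoxy)phenol | COc1ccc(Br)cc1Oc1c(O)c(Br)cc(Br)c1Br
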